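The 1,2-dioxolane (O1–O2–C3–C4–C5) is read as a cyclopropane into whose C–C bond dioxygen has been inserted: C3 and C5 are the ends of the broken bond, C4 is the untouched CH2, and C3 is a ketone carbon once the acetic acid arm is taken off. The key step, a Mn-catalysed aerobic ring expansion, turns the peroxide-free cyclopropanol 6 (any diastereomer) into dioxolanol 8, making both C–O bonds in one operation. C3 is then set trans to the chain by peroxycarbenium alkylation with a chiral imide enolate; separation of the diastereomers selects the 3R,5S series. Cross-metathesis and Julia–Kocienski olefination complete the triene.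

Key step: step 3

Remark on the chemistry: the radical ring expansion necessarily gives C5 as a racemate. The absolute configuration is therefore secured in step 5 by chromatographic separation of diastereomeric N-acyl oxazolidinones, so at most half of the material is carried on. The oxidation-sensitive triene is introduced only after the peroxide ring is complete.

Step 1
Reactants: 1 7-bromohept-1-ene; 2 3-methylbut-3-en-2-one
Product: 4 trimethyl[(3-methylundeca-2,10-dien-2-yl)oxy]silane (E/Z mixture), via hept-6-en-1-ylmagnesium bromide 3 (not isolated)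
Conditions: Mg, THF, rt; then 2, CuBr·SMe2 (5 mol %), TMSCl, DMPU, THF, −78 °C
Reagents that add atoms: trimethylsilyl chloride, C[Si](C)(C)Cl
Why: Copper-catalysed conjugate addition of the Grignard reagent to the α-methylene ketone, accelerated by TMSCl, should trap the enolate regiospecifically as the tetrasubstituted silyl enol ether, whose E/Z ratio is irrelevant because both isomers converge later.

Step 2
Reactants: 4 trimethyl[(3-methylundeca-2,10-dien-2-yl)oxy]silane
Product: 6 1,2-dimethyl-2-(oct-7-en-1-yl)cyclopropan-1-ol (racemic mixture of diastereomers), via silyl cyclopropyl ether 5 (not isolated)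
Conditions: Et2Zn (1.2 equiv), CH2I2 (1.2 equiv), CH2Cl2, 0 °C → rt; aqueous work-up; then K2CO3 (cat.), MeOH, 0 °C
Reagents that add atoms: diiodomethane, ICI
Why: The Furukawa-modified Simmons–Smith cyclopropanation should be much faster on the electron-rich silyl enol ether than on the remote monosubstituted alkene, and mild methanolysis then frees the tertiary cyclopropanol, the two new stereocentres forming as an inconsequential mixture.

Step 3
Reactants: 6 1,2-dimethyl-2-(oct-7-en-1-yl)cyclopropan-1-ol
Product: 8 3,5-dimethyl-5-(oct-7-en-1-yl)-1,2-dioxolan-3-ol (racemic at C5; C3 epimers), via hydroperoxy ketone 7 (not isolated)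
Conditions: Mn(acac)2 (2 mol %), O2 (1 atm), PhH, rt
Reagents that add atoms: dioxygen, O=O
Why: A Mn(III) cyclopropoxide should undergo β-scission of the more substituted C1–C2 bond to give Mn(II) and the tertiary β-keto alkyl radical, which captures O2; the peroxyl radical is reduced by Mn(II) and protonated to hydroperoxy ketone 7, closing the redox cycle. The closest known reaction type is the Mn(II)- or Co(II)-catalysed aerobic oxidation of cyclopropanols to 3-hydroxy-1,2-dioxolanes. The dioxolane closes by 5-exo-trig addition of the OOH group to the ketone C=O, so the three cyclopropane carbons and the two atoms of O2 make up the five-membered ring (three-to-five ring expansion). C5 is formed at a planar radical and is therefore racemic, and C3 is an equilibrating hemiketal centre (both are settled in step 5), which also means that both cyclopropanol diastereomers converge on the same product. The step needs regioselective scission, secured by the quaternary C2 (tertiary versus primary radical), and chemoselectivity over the terminal alkene, secured by the absence of any H-atom donor or hydrometalating species and by the very fast capture of the radical by O2.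

Step 4
Reactants: 8 3,5-dimethyl-5-(oct-7-en-1-yl)-1,2-dioxolan-3-ol
Product: 9 3-methoxy-3,5-dimethyl-5-(oct-7-en-1-yl)-1,2-dioxolane (racemic at C5; C3 epimers)
Conditions: MeOH, PPTS (cat.), 3 Å MS, rt
Reagents that add atoms: methanol, CO
Why: Acid-catalysed ketal exchange through the peroxycarbenium ion should convert the hemiketal into a peroxyketal with a methoxy leaving group, both C3 epimers being equally useful because they ionise to the same cation.

Step 5
Reactants: 9 3-methoxy-3,5-dimethyl-5-(oct-7-en-1-yl)-1,2-dioxolane; 10 (4S)-3-acetyl-4-benzyl-1,3-oxazolidin-2-one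
Product: 12 (4S)-4-benzyl-3-{2-[(3R,5S)-3,5-dimethyl-5-(oct-7-en-1-yl)-1,2-dioxolan-3-yl]acetyl}-1,3-oxazolidin-2-one (single diastereomer after chromatography), via chlorotitanium enolate 11 (not isolated)
Conditions: 10, TiCl4, i-Pr2NEt, CH2Cl2, 0 °C; then 9, TiCl4, −78 → −40 °C; chromatographic separation of the diastereomers
Reagents that add atoms: none
Why: Soft enolisation gives a chlorotitanium imide enolate that should alkylate the peroxycarbenium ion released from 9 by TiCl4 (SN1-type Mukaiyama-like substitution of a 3-alkoxy-1,2-dioxolane by an enol nucleophile), attack occurring anti to the larger, pseudoequatorial C5 chain so that C3 is set trans to it, and the two trans diastereomers that arise from the two C5 enantiomers are then separated, which selects the 3R,5S series.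

Step 6
Reactants: 12 (4S)-4-benzyl-3-{2-[(3R,5S)-3,5-dimethyl-5-(oct-7-en-1-yl)-1,2-dioxolan-3-yl]acetyl}-1,3-oxazolidin-2-one
Product: 13 2-[(3R,5S)-3,5-dimethyl-5-(oct-7-en-1-yl)-1,2-dioxolan-3-yl]acetic acid
Conditions: LiOH, H2O2, THF/H2O, 0 °C; then Na2SO3; HCl to pH 3
Reagents that add atoms: hydrogen peroxide (as lithium hydroperoxide), OO
Why: Hydroperoxide anion should cleave the exocyclic imide carbonyl selectively (standard removal of an N-acyl oxazolidinone auxiliary) without touching the fully substituted dialkyl peroxide, the alkene or either stereocentre.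

Step 7
Reactants: 13 2-[(3R,5S)-3,5-dimethyl-5-(oct-7-en-1-yl)-1,2-dioxolan-3-yl]acetic acid; 14 (E)-but-2-enal
Product: 15 2-[(3R,5S)-3,5-dimethyl-5-[(E)-9-oxonon-7-en-1-yl]-1,2-dioxolan-3-yl]acetic acid
Conditions: Grubbs II catalyst (5 mol %), 14 (5 equiv), CH2Cl2, 40 °C
Reagents that add atoms: none
Why: Olefin cross-metathesis of the terminal alkene with an excess of the enal partner should be thermodynamically E-selective, and free carboxylic acids and hindered dialkyl peroxides are tolerated by the Ru alkylidene.

Step 8
Reactants: 16 (Z)-hex-3-en-1-ol; 17 1-phenyl-1H-tetrazole-5-thiol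
Product: 18 5-[(Z)-hex-3-en-1-ylsulfanyl]-1-phenyl-1H-tetrazole
Conditions: PPh3, DIAD, THF, 0 °C → rt
Reagents that add atoms: none
Why: Mitsunobu thioetherification of the primary alcohol with the acidic tetrazole thiol should proceed under neutral conditions that leave the Z-alkene untouched.

Step 9
Reactants: 18 5-[(Z)-hex-3-en-1-ylsulfanyl]-1-phenyl-1H-tetrazole
Product: 19 5-[(Z)-hex-3-en-1-ylsulfonyl]-1-phenyl-1H-tetrazole
Conditions: (NH4)6Mo7O24·4H2O (cat.), 30% H2O2, EtOH, 0 °C → rt
Reagents that add atoms: hydrogen peroxide, OO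
Why: Molybdate-catalysed oxidation with H2O2 should take the sulfide to the sulfone chemoselectively, the isolated Z-alkene being inert to the peroxomolybdate at room temperature.

Step 10
Reactants: 15 2-[(3R,5S)-3,5-dimethyl-5-[(E)-9-oxonon-7-en-1-yl]-1,2-dioxolan-3-yl]acetic acid; 19 5-[(Z)-hex-3-en-1-ylsulfonyl]-1-phenyl-1H-tetrazole
Product: 21 2-[(3R,5S)-3,5-dimethyl-5-[(7E,9E,12Z)-pentadeca-7,9,12-trien-1-yl]-1,2-dioxolan-3-yl]acetic acid, via potassium sulfonyl carbanion 20 (not isolated)
Conditions: 19 (2.3 equiv), KHMDS (2.2 equiv), THF, −78 °C; then 15, −78 °C → rt; dilute HCl work-up (argon, BHT)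
Reagents that add atoms: none
Why: Julia–Kocienski olefination of the enal with the metalated phenyltetrazolyl sulfone should form the new C9=C10 bond with E geometry through addition, Smiles rearrangement and anti-elimination, one extra equivalent of carbanion serving to turn the acid into an inert carboxylate, while the Z-alkene and both ring stereocentres are untouched.

Compound list
1 | 7-bromohept-1-ene | C=CCCCCCBr | starting material
2 | 3-methylbut-3-en-2-one | CC(=O)C(C)=C | starting material
3 | hept-6-en-1-ylmagnesium bromide | C=CCCCCC[Mg]Br | intermediate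
4 | trimethyl[(3-methylundeca-2,10-dien-2-yl)oxy]silane (E/Z mixture) | CC(O[Si](C)(C)C)=C(C)CCCCCCC=C | intermediate
5 | trimethyl{[1,2-dimethyl-2-(oct-7-en-1-yl)cyclopropyl]oxy}silane (racemic, mixture of diastereomers) | CC1(O[Si](C)(C)C)CC1(C)CCCCCCC=C | intermediate
6 | 1,2-dimethyl-2-(oct-7-en-1-yl)cyclopropan-1-ol (racemic, mixture of diastereomers) | CC1(O)CC1(C)CCCCCCC=C | intermediate
7 | 4-hydroperoxy-4-methyldodec-11-en-2-one (racemic) | CC(=O)CC(C)(OO)CCCCCCC=C | intermediate
8 | 3,5-dimethyl-5-(oct-7-en-1-yl)-1,2-dioxolan-3-ol (racemic at C5, C3 epimers) | CC1(O)CC(C)(CCCCCCC=C)OO1 | intermediate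
9 | 3-methoxy-3,5-dimethyl-5-(oct-7-en-1-yl)-1,2-dioxolane (racemic at C5, C3 epimers) | COC1(C)CC(C)(CCCCCCC=C)OO1 | intermediate
10 | (4S)-3-acetyl-4-benzyl-1,3-oxazolidin-2-one | CC(=O)N1C(=O)OC[C@@H]1Cc1ccccc1 | starting material
11 | trichlorotitanium enolate of (4S)-3-acetyl-4-benzyl-1,3-oxazolidin-2-one | C=C(O[Ti](Cl)(Cl)Cl)N1C(=O)OC[C@@H]1Cc1ccccc1 | intermediate
12 | (4S)-4-benzyl-3-{2-[(3R,5S)-3,5-dimethyl-5-(oct-7-en-1-yl)-1,2-dioxolan-3-yl]acetyl}-1,3-oxazolidin-2-one | C=CCCCCCC[C@@]1(C)C[C@](C)(CC(=O)N2C(=O)OC[C@@H]2Cc2ccccc2)OO1 | intermediate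
13 | 2-[(3R,5S)-3,5-dimethyl-5-(oct-7-en-1-yl)-1,2-dioxolan-3-yl]acetic acid | C=CCCCCCC[C@@]1(C)C[C@](C)(CC(=O)O)OO1 | intermediate
14 | (E)-but-2-enal | C/C=C/C=O | starting material
15 | 2-[(3R,5S)-3,5-dimethyl-5-[(E)-9-oxonon-7-en-1-yl]-1,2-dioxolan-3-yl]acetic acid | O=C/C=C/CCCCCC[C@@]1(C)C[C@](C)(CC(=O)O)OO1 | intermediate
16 | (Z)-hex-3-en-1-ol | CC/C=C\CCO | starting material
17 | 1-phenyl-1H-tetrazole-5-thiol | Sc1nnnn1-c1ccccc1 | starting material
18 | 5-[(Z)-hex-3-en-1-ylsulfanyl]-1-phenyl-1H-tetrazole | CC/C=C\CCSc1nnnn1-c1ccccc1 | intermediate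
19 | 5-[(Z)-hex-3-en-1-ylsulfonyl]-1-phenyl-1H-tetrazole | CC/C=C\CCS(=O)(=O)c1nnnn1-c1ccccc1 | intermediate
20 | potassium (Z)-1-[(1-phenyl-1H-tetrazol-5-yl)sulfonyl]hex-3-en-1-ide | CC/C=C\C[CH-]S(=O)(=O)c1nnnn1-c1ccccc1.[K+] | intermediate
21 | 2-[(3R,5S)-3,5-dimethyl-5-[(7E,9E,12Z)-pentadeca-7,9,12-trien-1-yl]-1,2-dioxolan-3-yl]acetic acid | CC/C=C\C/C=C/C=C/CCCCCC[C@@]1(C)C[C@](C)(CC(=O)O)OO1 | target

Total step count: 10.
Longest linear sequence: 8 steps (steps 1–7 and 10); steps 8 and 9 make the sulfone in a side branch.

Steps most likely to fail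

Step 3 (key step). The radical chain may be diverted before the hemiketal closes: Mn-promoted O–O homolysis of the hydroperoxide to β-hydroxy or epoxy ketone, or hydrogen abstraction at the allylic positions. The fallback leaves the aerobic chain and brings in the peroxide ionically. It sets out from silyl cyclopropyl ether 5: FeCl3 in DMF at 0 °C (one-electron oxidative ring opening of the siloxycyclopropane with chlorine transfer to the tertiary radical) should give 4-chloro-4-methyldodec-11-en-2-one F1. Silver-assisted perhydrolysis of the tertiary chloride (AgOTf, anhydrous H2O2 in Et2O, 0 °C) should then give hydroperoxy ketone 7, which closes spontaneously, and the route is rejoined at 8.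

Step 5. The acetate-derived titanium enolate may react sluggishly with the hindered tertiary peroxycarbenium ion, facial selectivity at C3 may be poor, or the two trans imides may co-elute. The fallback separates C–C bond formation from resolution and sets out from 9. TiCl4 and commercial 1-(tert-butyldimethylsilyloxy)-1-methoxyethene in CH2Cl2 at −78 °C (the silyl ketene acetal version of the substitution) should give racemic trans methyl 2-[3,5-dimethyl-5-(oct-7-en-1-yl)-1,2-dioxolan-3-yl]acetate F2. Saponification (LiOH, THF/H2O) gives the racemic trans acid F3. This is resolved by fractional crystallisation of its salt with (R)-1-phenylethylamine (or, failing crystallinity, on a chiral stationary phase); acidification returns the route to 13.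

Step 10. Proton transfer from the free acid and aggregation of the potassium carboxylate may deplete or slow the carbanion, so that self-condensation of the metalated sulfone and erosion of E-selectivity take over. The fallback gives up the protecting-group-free endgame and sets out from 15. Esterification with TMSCHN2 (PhMe/MeOH, 0 °C) gives methyl 2-[(3R,5S)-3,5-dimethyl-5-[(E)-9-oxonon-7-en-1-yl]-1,2-dioxolan-3-yl]acetate F4. Julia–Kocienski olefination with 1.2 equiv of 20 (KHMDS, DME, −78 °C) gives methyl 2-[(3R,5S)-3,5-dimethyl-5-[(7E,9E,12Z)-pentadeca-7,9,12-trien-1-yl]-1,2-dioxolan-3-yl]acetate F5. Saponification (LiOH, THF/H2O, 0 °C → rt) rejoins the route at 21.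

Further compounds
F1 | step 3 | 4-chloro-4-methyldodec-11-en-2-one (racemic) | CC(=O)CC(C)(Cl)CCCCCCC=C
F2 | step 5 | methyl 2-[3,5-dimethyl-5-(oct-7-en-1-yl)-1,2-dioxolan-3-yl]acetate, racemic trans (3R,5S plus 3S,5R) | C=CCCCCCC[C@@]1(C)C[C@](C)(CC(=O)OC)OO1.C=CCCCCCC[C@]1(C)C[C@@](C)(CC(=O)OC)OO1
F3 | step 5 | 2-[3,5-dimethyl-5-(oct-7-en-1-yl)-1,2-dioxolan-3-yl]acetic acid, racemic trans (3R,5S plus 3S,5R) | C=CCCCCCC[C@@]1(C)C[C@](C)(CC(=O)O)OO1.C=CCCCCCC[C@]1(C)C[C@@](C)(CC(=O)O)OO1
F4 | step 10 | methyl 2-[(3R,5S)-3,5-dimethyl-5-[(E)-9-oxonon-7-en-1-yl]-1,2-dioxolan-3-yl]acetate | O=C/C=C/CCCCCC[C@@]1(C)C[C@](C)(CC(=O)OC)OO1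
F5 | step 10 | methyl 2-[(3R,5S)-3,5-dimethyl-5-[(7E,9E,12Z)-pentadeca-7,9,12-trien-1-yl]-1,2-dioxolan-3-yl]acetate | CC/C=C\C/C=C/C=C/CCCCCC[C@@]1(C)C[C@](C)(CC(=O)OC)OO1
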